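Two routes compete for one reagent, so I compare their rates: the onward step to target against the side reaction to uncatalysed product.

    substrate + free catalyst ⇌ free catalyst + intermediate (K1 = 0.318, k1 = 384 /M/s, Ea1 = 43.0 kJ/mol, ΔH1 = −77.0 kJ/mol)
    substrate + reagent → uncatalysed product (k2 = 0.00892 /M/s, Ea2 = 80.0 kJ/mol)
    reagent + second catalyst + intermediate → second catalyst + target (k3 = 3.87 /M²/s, Ea3 = 37.0 kJ/mol)
    second catalyst ⇌ dormant form (K4 = 0.010, k4 = 0.00275 /s, Ea4 = 81.0 kJ/mol, ΔH4 = −20.0 kJ/mol)
    (constants at 50 °C)

| setting | elm | cedar |
|---|---|---|
| substrate | 0.20 M | 0.20 M |
| reagent | 0.160 M | 0.160 M |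
| free catalyst | 0.10 mM | 0.10 mM |
| second catalyst | 20 mM | 20 mM |
| temperature | 35 °C | 50 °C |
| time | 8.0 min | 8.0 min |

- all constants are for 50 °C and move with temperature by the activation energies and enthalpies

1. which flask leads in share of target in all that became target or uncatalysed product ("all alike" within 1.5 percentage points) (elm / cedar / all alike)
2. share of target in all that became target or uncatalysed product, elm
3. share of target in all that became target or uncatalysed product, cedar

**My reckoning, fastest rung first**

1. The rule: dividing the two rate laws cancels reagent. Target per uncatalysed product is then S = P·x. Here P is the onward constant times second catalyst over the side constant, and x is intermediate over substrate. P is 8.68 in cedar and 18.9 in elm.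

2. In cedar, second catalyst and dormant form balance within 3.64 s, with 0.990% dormant. I count second catalyst whole there, and in elm too.

3. The equilibrium step between substrate and intermediate relaxes in 6.28 s in cedar and 31.9 s in elm, both shorter than the 8.0 min run. My first answer is therefore x = K, the equilibrium constant: 0.318 in cedar, 1.28 in elm. That gives S of 2.76 and 24.3.

4. The onward step, pseudo-first-order in intermediate, takes 80.7 s in cedar and 158 s in elm with reagent at its charge. So I go round again. Let d be the onward rate over the fall-back rate of intermediate: 0.103 in cedar, 0.461 in elm. Then x = K/(1 + d), and S becomes 2.50 in cedar and 16.6 in elm. This S, the selectivity factor, is my estimate of target formed per uncatalysed product with reagent held at its charge.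

5. Slowest rung: substrate's time against reagent in the side reaction is 11.7 min in cedar and 49.8 min in elm, both longer than the run. The side reaction runs from the first second, and elm's build-up of intermediate is the slower, so I expect elm a little below my figure.

6. S/(1 + S) gives 94.3% for elm and 71.5% for cedar, so the leader is elm.

**The forecast**

The forecast starts from “Step 1 equilibrates quickly”. It names elm, with 94.7% (93.8% to 95.5%) for elm and 72.3% (71.3% to 73.2%) for cedar. It holds x near 1.15 in elm, where I get 0.876.

**The result**

The flasks give 93.9% in elm and 71.4% in cedar, so elm leads, inside both forecast ranges. In elm, reagent use by the onward step over that by the side reaction reads 10 at 0.602 min and 23 at 8.00 min, with my S between them. The cedar share moves 5 points, past the forecast's range, at 15.6 mM or 26.5 mM of second catalyst.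

**A second flask**

Take elm with free catalyst at 2.5 × 10⁻⁵ M: d grows to 1.85, so S is 8.53 and the share 89.5%. The flask gives 88.2%.

(All constants stand for no real mixture; what happens was integrated by code.)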